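The synthesis rests on cutting the side chain between C5′, the β-carbon of the enone, and C6′, the first carbon of the nonyl tail. In one flask an acetylide opens a temporary dihydrocoumarin ring (lactone between O5 of the benzene ring and C3′) in a tricyclic 3-ethoxyphthalide, and a dinonylcuprate adds to the terminal carbon of the resulting alk-1-yn-3-one: the C5′–C6′ bond and the (E)-C4′=C5′ alkene arise together. The step exploits the electrophilic enone β-carbon C5′ and the O5 phenol ortho to the C6 chain. A Diels–Alder aromatisation builds the benzene ring; C4 formylation, lactol release and an enzymatic dynamic resolution at C3 complete the synthesis.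

Key step: step 4

Numbering: phthalide (isobenzofuran-1(3H)-one) atoms are C1(=O), O2, C3, C3a, C4–C7, C7a; the chain on C6 is C1′–C14′ (C3′ ketone, C4′=C5′ alkene, C6′–C14′ nonyl).

Remark: C3 is a hemiacylal (lactol) carbon that can epimerise through the open formyl acid; it is therefore set in the last two steps under enzyme control, and 15 is to be isolated and kept cold, neutral and aprotic. Compounds 9–13 are racemic at C3.

Step 1
Reactants: 1 3,3-diethoxyprop-1-yne
Product: 3 ethyl 4,4-diethoxybut-2-ynoate, via lithium acetylide 2 (not isolated)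
Conditions: n-BuLi (1.05 equiv), THF, −78 °C; ClCO2Et, −78 → 0 °C
Reagents that add atoms: ethyl chloroformate, CCOC(=O)Cl
Why: C-acylation of a lithium acetylide with a chloroformate; the diethyl acetal is inert to n-BuLi at −78 °C.

Step 2
Reactants: 4 diethyl 2-acetylpentanedioate
Product: 5 ethyl 4-[ethoxy(trimethylsilyloxy)methylidene]-5-(trimethylsilyloxy)hex-5-enoate (ketene-acetal geometry undefined; used crude)
Conditions: TMSOTf (2.2 equiv), Et3N (2.5 equiv), Et2O, 0 °C → rt; decant from the ammonium salt, concentrate
Reagents that add atoms: trimethylsilyl trifluoromethanesulfonate, C[Si](C)(C)OS(=O)(=O)C(F)(F)F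
Why: Double O-silylation of a β-keto ester by soft enolisation (silyl triflate/tertiary amine) should give first the silyl enol ether and then, by γ-deprotonation of the vinylogous ester, the 1-ethoxy-1,3-bis(silyloxy)diene, while the isolated side-chain ester, which lacks this double activation, is expected to stay untouched.

Step 3
Reactants: 5 bis(silyloxy)diene; 3 ethyl 4,4-diethoxybut-2-ynoate
Product: 9 tricyclic bis-lactone (rac-3-ethoxy-7-hydroxyphthalide whose O5 and C6 are bridged by –C(=O)CH2CH2– as a dihydrocoumarin ring), via cycloadduct 6 (not isolated), via bis-silyl benzoate 7 (not isolated), via resorcylate diester 8 (not isolated)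
Conditions: PhMe, 100 °C; then TsOH·H2O (0.1 equiv), H2O (2 equiv), PhMe, 60 → 110 °C with distillation of EtOH
Reagents that add atoms: water, O
Why: Diels–Alder reaction of a 1-alkoxy-1,3-bis(silyloxy)diene with an alkynoate followed by loss of ethanol (aromatisation), in which the nucleophilic CH2 terminus bonds to the acetal-bearing β-carbon and the ketene-acetal carbon to the ester-bearing α-carbon so that the 3-alkyl-2,4-dihydroxy-6-(diethoxymethyl)benzoate pattern is fixed; acid then removes the silyl groups, closes the acetal onto the neighbouring ester as the racemic 3-ethoxyphthalide (pseudo-ester) and lactonises the chain ester onto the non-chelated, more nucleophilic O5–H.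

Step 4
Reactants: 9 tricyclic bis-lactone
Product: 11 rac-3-ethoxy-5,7-dihydroxy-6-[(4E)-3-oxotetradec-4-en-1-yl]isobenzofuran-1(3H)-one, via ynone 10 (not isolated)
Conditions: HC≡CMgBr (2.15 equiv), THF, −40 → −10 °C; Ar purge; (n-C9H19)2CuMgBr (2 equiv, from n-C9H19MgBr and CuBr·SMe2), −78 → −30 °C; aq NH4Cl; then I2 (5 mol %), CH2Cl2, rt
Reagents that add atoms: ethynylmagnesium bromide, C#C[Mg]Br; n-nonylmagnesium bromide (delivered as its cuprate), CCCCCCCCC[Mg]Br
Why: The first equivalent of acetylide deprotonates O7–H and the second adds once to the aryl δ-lactone carbonyl (the future C3′), whose ring-opening frees the O5 phenoxide and the alk-1-yn-3-one 10; the magnesium dinonylcuprate then adds its nonyl group to the terminal alkyne carbon C5′ (syn-carbocupration, i.e. 1,4-addition), and protonation gives the C4′=C5′ alkene, so that lactone, C2 unit and C9 chain are joined in one flask. The closest known reaction types are mono-addition of a metal acetylide to a dihydrocoumarin and conjugate addition of an organocuprate to a terminal ynone. No ring is closed; the temporary dihydrocoumarin ring is opened. No stereocentre is formed; the E geometry follows from syn addition and is secured thermodynamically by iodine-catalysed equilibration of any Z isomer. The step needs attack at the lactone carbonyl and not at the phthalide carbonyl or C3, which the ortho phenoxide (vinylogous carbonate character) and the low temperature should secure, and cuprates are inert to the pseudo-ester. It also needs single acetylide addition (small excess, ≤ −10 °C, residual acetylide ending as a non-transferable ligand on copper) and 1,4- over 1,2-delivery of the nonyl group (soft cuprate).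

Step 5
Reactants: 11 enone
Product: 13 rac-3,5,7-trihydroxy-1-oxo-6-[(4E)-3-oxotetradec-4-en-1-yl]-1,3-dihydroisobenzofuran-4-carbaldehyde, via ethoxy aldehyde 12 (not isolated)
Conditions: MgCl2 (4 equiv), Et3N (8 equiv), (CH2O)n (10 equiv), THF, 65 °C; then 1 M HCl, THF, 45 °C
Reagents that add atoms: paraformaldehyde (as formaldehyde), C=O; water, O
Why: Magnesium-phenoxide-directed ortho-formylation (Casnati–Skattebøl) should deliver formaldehyde from the O5 phenoxide to C4, the only free ring position, a second formaldehyde oxidising the hydroxymethyl stage by hydride transfer, and aqueous acid then hydrolyses the 3-ethoxy pseudo-ester to the racemic lactol.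

Step 6
Reactants: 13 racemic lactol
Product: 14 (3R)-4-formyl-5,7-dihydroxy-1-oxo-6-[(4E)-3-oxotetradec-4-en-1-yl]-1,3-dihydroisobenzofuran-3-yl acetate
Conditions: immobilised Burkholderia cepacia lipase, vinyl acetate (5 equiv), PhMe, 40 °C
Reagents that add atoms: vinyl acetate, CC(=O)OC=C
Why: Lipase-catalysed acylative dynamic kinetic resolution of a pseudo-acid lactol: the C3 epimers interconvert through the open formyl acid while the enzyme should acetylate the (3R)-lactol faster (empirical rule for secondary alcohols, aryl carbon as large and ring O–C(=O) as medium group, sense to be confirmed), so C3 is set by the enzyme; the two phenols are hydrogen-bonded to ortho carbonyls and are poor lipase substrates.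

Step 7
Reactants: 14 (3R)-acetate
Product: 15 (3R)-3,5,7-trihydroxy-1-oxo-6-[(4E)-3-oxotetradec-4-en-1-yl]-1,3-dihydroisobenzofuran-4-carbaldehyde
Conditions: same lipase, n-BuOH (5 equiv), MTBE, 20 °C; filter, evaporate cold
Reagents that add atoms: none
Why: Enzymatic transesterification (butanolysis) cleaves the acetyl C–O bond and leaves the C3–O bond intact, so the configuration set in step 6 should be retained, and the matching (R)-preference of the same enzyme should further raise the enantiomeric purity.

Compound list
1 | 3,3-diethoxyprop-1-yne | CCOC(OCC)C#C | starting material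
2 | (3,3-diethoxyprop-1-yn-1-yl)lithium | CCOC(OCC)C#C[Li] | intermediate
3 | ethyl 4,4-diethoxybut-2-ynoate | CCOC(=O)C#CC(OCC)OCC | intermediate
4 | diethyl 2-acetylpentanedioate | CCOC(=O)CCC(C(C)=O)C(=O)OCC | starting material
5 | ethyl 4-[ethoxy(trimethylsilyloxy)methylidene]-5-(trimethylsilyloxy)hex-5-enoate | CCOC(=O)CCC(C(=C)O[Si](C)(C)C)=C(OCC)O[Si](C)(C)C | intermediate
6 | ethyl 2-(diethoxymethyl)-6-ethoxy-5-(3-ethoxy-3-oxopropyl)-4,6-bis(trimethylsilyloxy)cyclohexa-1,4-diene-1-carboxylate (racemic) | CCOC(=O)CCC1=C(O[Si](C)(C)C)CC(C(OCC)OCC)=C(C(=O)OCC)C1(OCC)O[Si](C)(C)C | intermediate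
7 | ethyl 6-(diethoxymethyl)-3-(3-ethoxy-3-oxopropyl)-2,4-bis(trimethylsilyloxy)benzoate | CCOC(=O)CCc1c(O[Si](C)(C)C)cc(C(OCC)OCC)c(C(=O)OCC)c1O[Si](C)(C)C | intermediate
8 | ethyl 6-(diethoxymethyl)-3-(3-ethoxy-3-oxopropyl)-2,4-dihydroxybenzoate | CCOC(=O)CCc1c(O)cc(C(OCC)OCC)c(C(=O)OCC)c1O | intermediate
9 | tricyclic bis-lactone: rac-3-ethoxy-7-hydroxyphthalide with O5 and C6 bridged by –C(=O)CH2CH2– (dihydrocoumarin ring) | O=C1CCc2c(O1)cc3c(c2O)C(=O)OC3OCC | intermediate
10 | rac-3-ethoxy-5,7-dihydroxy-6-(3-oxopent-4-yn-1-yl)isobenzofuran-1(3H)-one | C#CC(=O)CCc1c(O)cc2c(c1O)C(=O)OC2OCC | intermediate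
11 | rac-3-ethoxy-5,7-dihydroxy-6-[(4E)-3-oxotetradec-4-en-1-yl]isobenzofuran-1(3H)-one | CCCCCCCCC/C=C/C(=O)CCc1c(O)cc2c(c1O)C(=O)OC2OCC | intermediate
12 | rac-3-ethoxy-5,7-dihydroxy-1-oxo-6-[(4E)-3-oxotetradec-4-en-1-yl]-1,3-dihydroisobenzofuran-4-carbaldehyde | CCCCCCCCC/C=C/C(=O)CCc1c(O)c(C=O)c2c(c1O)C(=O)OC2OCC | intermediate
13 | rac-3,5,7-trihydroxy-1-oxo-6-[(4E)-3-oxotetradec-4-en-1-yl]-1,3-dihydroisobenzofuran-4-carbaldehyde | CCCCCCCCC/C=C/C(=O)CCc1c(O)c(C=O)c2c(c1O)C(=O)OC2O | intermediate
14 | (3R)-4-formyl-5,7-dihydroxy-1-oxo-6-[(4E)-3-oxotetradec-4-en-1-yl]-1,3-dihydroisobenzofuran-3-yl acetate | CCCCCCCCC/C=C/C(=O)CCc1c(O)c(C=O)c2c(c1O)C(=O)O[C@H]2OC(C)=O | intermediate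
15 | (3R)-3,5,7-trihydroxy-1-oxo-6-[(4E)-3-oxotetradec-4-en-1-yl]-1,3-dihydroisobenzofuran-4-carbaldehyde | CCCCCCCCC/C=C/C(=O)CCc1c(O)c(C=O)c2c(c1O)C(=O)O[C@H]2O | target

Total step count: 7. Longest linear sequence: 6 steps (steps 2–7 from compound 4; step 1 is a one-step branch that joins at step 3).

Steps most likely to fail

Step 5. The enone may not survive the warm, basic, formaldehyde-rich medium (hydroxymethylation at C2′ by soft enolisation, intermolecular oxa-Michael addition of phenoxide), and the oxidation of the hydroxymethyl stage may stall. Fallback: the enone is masked before formylation. Starting from 11, thiophenol (cat. Et3N, CH2Cl2) should add to C5′ to give the β-phenylsulfanyl ketone rac-3-ethoxy-5,7-dihydroxy-6-[3-oxo-5-(phenylsulfanyl)tetradecyl]isobenzofuran-1(3H)-one F1. Electrophilic Rieche formylation at C4 (Cl2CHOMe, TiCl4, CH2Cl2, −20 °C) with a warm acidic aqueous work-up, which also hydrolyses the pseudo-ester, should give the formyl lactol sulfide 3,5,7-trihydroxy-1-oxo-6-[3-oxo-5-(phenylsulfanyl)tetradecyl]-1,3-dihydroisobenzofuran-4-carbaldehyde F2. NaIO4 (MeOH/H2O, 0 °C) should give the sulfoxide 3,5,7-trihydroxy-1-oxo-6-[3-oxo-5-(phenylsulfinyl)tetradecyl]-1,3-dihydroisobenzofuran-4-carbaldehyde F3, whose thermal syn-elimination (PhMe, 80 °C) regenerates the (E)-enone and returns to the route at 13.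

Step 4. The ynone may meet the acetylide too early (second addition, or proton transfer that stalls lactone opening), ring opening may be incomplete before the cuprate is added, and Z→E equilibration may be incomplete. Fallback: the two events are separated and the nonyl group is delivered by palladium catalysis with fixed alkene geometry. From 9, lithium acetylide (THF, −78 °C, AcOH quench at −78 °C) should give isolated ynone 10. Hydroiodination (NaI, AcOH, then acid-catalysed equilibration) should give the β-iodoenone rac-3-ethoxy-5,7-dihydroxy-6-[(4E)-5-iodo-3-oxopent-4-en-1-yl]isobenzofuran-1(3H)-one F4. B-alkyl Suzuki–Miyaura coupling with 9-nonyl-9-borabicyclo[3.3.1]nonane F5 (from non-1-ene and 9-BBN-H; PdCl2(dppf), K3PO4, DMF, 50 °C) forms the same C5′–C6′ bond with retention and returns to the route at 11.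

Step 6. Acyl transfer to the hindered C3 hydroxyl may be slow or poorly selective, so that background acetylation or incomplete enantioselection erodes the configuration that step 7 has to preserve. Fallback: no acyl derivative is made. Racemic 13 is resolved directly by preparative chromatography on a chiral stationary phase at low temperature with a non-protic eluent, the unwanted enantiomer being left to re-equilibrate through the open form and recycled. The (3R) fraction is 15, so the fallback sets out from 13 and returns at 15 without new compounds.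

Further compounds
F1 | step 5 | rac-3-ethoxy-5,7-dihydroxy-6-[3-oxo-5-(phenylsulfanyl)tetradecyl]isobenzofuran-1(3H)-one (diastereomer mixture) | CCCCCCCCCC(Sc1ccccc1)CC(=O)CCc1c(O)cc2c(c1O)C(=O)OC2OCC
F2 | step 5 | 3,5,7-trihydroxy-1-oxo-6-[3-oxo-5-(phenylsulfanyl)tetradecyl]-1,3-dihydroisobenzofuran-4-carbaldehyde (stereoisomer mixture) | CCCCCCCCCC(Sc1ccccc1)CC(=O)CCc1c(O)c(C=O)c2c(c1O)C(=O)OC2O
F3 | step 5 | 3,5,7-trihydroxy-1-oxo-6-[3-oxo-5-(phenylsulfinyl)tetradecyl]-1,3-dihydroisobenzofuran-4-carbaldehyde (stereoisomer mixture) | CCCCCCCCCC(CC(=O)CCc1c(O)c(C=O)c2c(c1O)C(=O)OC2O)S(=O)c1ccccc1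
F4 | step 4 | rac-3-ethoxy-5,7-dihydroxy-6-[(4E)-5-iodo-3-oxopent-4-en-1-yl]isobenzofuran-1(3H)-one | I/C=C/C(=O)CCc1c(O)cc2c(c1O)C(=O)OC2OCC
F5 | step 4 | 9-nonyl-9-borabicyclo[3.3.1]nonane | CCCCCCCCCB1C2CCCC1CCC2
F0 | step 6 | none | none
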